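**Retrosynthetic overview**

1. Ring numbering O1–C2(=O)–C3(CH3)=C4(OH)–C5(=C6H–C7). The last step is a one-pot [3+2] annulation that forms C3–C4 (C-acylation) and O1–C5 (copper-catalysed O-vinylation) between the bis-silyl ketene acetal of propanoic acid (O1–C2–C3) and an (E)-2-bromo-2-enoyl chloride (C4–C5 with the whole side chain).
2. Enabling feature: C4 and C5 are adjacent electrophilic carbons (an acyl carbon and the enol-ester carbon of the exocyclic C5=C6 bond), and O1 and C3 are the 1,3-related nucleophilic ends of a propanoate. The E geometry (C7 cis to C4) is stored beforehand as a vinylic C5–Br bond trans to C7 and carried over with retention.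
3. The bromo acid chloride comes from (E)-selective bromo-Horner–Wadsworth–Emmons olefination (C5=C6) of an α-methyl aldehyde. The aldehyde comes from Negishi sp3–sp2 coupling (C8–C9) of the zinc reagent of methyl (R)-3-bromo-2-methylpropanoate (source of the C7 stereocentre) with an (E,E)-dienyl iodide.
4. The dienyl iodide comes from Takai iodo-olefination (C9=C10) and Wittig olefination (C11=C12) of a 3-furylpropanal, which is assembled on 3,4-dibromofuran by two bromine–lithium exchanges (furan-3-carbaldehyde, then oxetane).
5. Ring order: both furans are bought as rings; the furan-2(5H)-one (tetronic acid) ring is the only ring made and is closed last.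

Key step: step 14

Remark: the tetronic acid is handled as its 4-hydroxy enol tautomer, and the C3 stereocentre that appears in the open-chain β-keto intermediates of the key step is left undefined because it is erased when the ring enolises.

**Route**

Step 1
Reactants: 1 3,4-dibromofuran; 2 furan-3-carbaldehyde
Product: 4 (4-bromofuran-3-yl)(furan-3-yl)methanol (racemic), via 3-bromo-4-lithiofuran 3 (not isolated)
Conditions: n-BuLi (1.0 equiv), Et2O, −78 °C; then 2, −78 °C; H2O
Reagents that add atoms: none
Why: Bromine–lithium exchange on one C–Br bond at −78 °C should give the 3-lithiofuran, which adds to the aldehyde (organolithium 1,2-addition) before it can isomerise to a 2-lithio species; the racemic carbinol centre is removed in step 2.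

Step 2
Reactants: 4 (4-bromofuran-3-yl)(furan-3-yl)methanol
Product: 5 3-bromo-4-(furan-3-ylmethyl)furan
Conditions: Et3SiH (3 equiv), CF3CO2H (3 equiv), CH2Cl2, −20 → 0 °C
Reagents that add atoms: none
Why: Ionic hydrogenation: ionisation of the doubly furyl-stabilised secondary carbinol gives a cation that is captured by hydride from the silane present in excess, and the furyl C–Br bond is inert to these conditions.

Step 3
Reactants: 5 3-bromo-4-(furan-3-ylmethyl)furan; 6 oxetane
Product: 8 3-[4-(furan-3-ylmethyl)furan-3-yl]propan-1-ol, via furyllithium 7 (not isolated)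
Conditions: n-BuLi (1.05 equiv), THF, −78 °C; then 6, BF3·OEt2, −78 °C; H2O
Reagents that add atoms: none
Why: A second bromine–lithium exchange (much faster than deprotonation of the diaryl CH2) followed by BF3-promoted SN2 opening of the strained oxetane by the aryllithium should install the hydroxypropyl arm in one operation.

Step 4
Reactants: 8 3-[4-(furan-3-ylmethyl)furan-3-yl]propan-1-ol
Product: 9 3-[4-(furan-3-ylmethyl)furan-3-yl]propanal
Conditions: Dess–Martin periodinane, pyridine, CH2Cl2, 0 °C → rt
Reagents that add atoms: none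
Why: Dess–Martin oxidation of a primary alcohol stops at the aldehyde, and the pyridine buffer protects the acid-sensitive furans.

Step 5
Reactants: 9 3-[4-(furan-3-ylmethyl)furan-3-yl]propanal; 10 2-(triphenyl-λ5-phosphanylidene)propanal
Product: 11 (2E)-5-[4-(furan-3-ylmethyl)furan-3-yl]-2-methylpent-2-enal
Conditions: toluene, 80 °C
Reagents that add atoms: none
Why: Wittig olefination with a formyl-stabilised ylide should give the (E)-trisubstituted enal (C11=C12), and the ylide reacts only with the more electrophilic saturated aldehyde, not with the enal product.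

Step 6
Reactants: 11 (2E)-5-[4-(furan-3-ylmethyl)furan-3-yl]-2-methylpent-2-enal
Product: 12 3-(furan-3-ylmethyl)-4-[(3E,5E)-6-iodo-4-methylhexa-3,5-dien-1-yl]furan
Conditions: CrCl2 (6 equiv), CHI3 (2 equiv), THF, 0 °C
Reagents that add atoms: iodoform, IC(I)I
Why: Takai olefination: the geminal dichromium species formed from CHI3 and divalent chromium adds to the aldehyde and eliminates to the (E)-vinyl iodide (C9=C10), leaving the existing trisubstituted alkene untouched.

Step 7
Reactants: 13 methyl (2R)-3-bromo-2-methylpropanoate; 12 3-(furan-3-ylmethyl)-4-[(3E,5E)-6-iodo-4-methylhexa-3,5-dien-1-yl]furan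
Product: 15 methyl (2S,4E,6E)-9-[4-(furan-3-ylmethyl)furan-3-yl]-2,6-dimethylnona-4,6-dienoate, via alkylzinc bromide 14 (not isolated)
Conditions: Zn, LiCl, THF, 40 °C; then 12, Pd(PPh3)4 (5 mol %), THF/DMA, 25–40 °C
Reagents that add atoms: none
Why: Zinc insertion into the primary C–Br bond gives a non-basic β-ester alkylzinc that keeps the chiral-pool stereocentre, and Negishi sp3–sp2 coupling at zerovalent palladium joins C8 to C9 with retention of the diene geometry; the descriptor changes from R to S only because the priorities change.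

Step 8
Reactants: 15 methyl (2S,4E,6E)-9-[4-(furan-3-ylmethyl)furan-3-yl]-2,6-dimethylnona-4,6-dienoate
Product: 16 (2S,4E,6E)-9-[4-(furan-3-ylmethyl)furan-3-yl]-2,6-dimethylnona-4,6-dienal
Conditions: i-Bu2AlH (1.1 equiv), CH2Cl2, −78 °C; MeOH quench at −78 °C, aqueous work-up
Reagents that add atoms: none
Why: Partial ester reduction: the tetrahedral aluminium hemiacetal is stable at −78 °C and releases the aldehyde only on work-up, so the α-stereocentre should not epimerise; the aldehyde is used at once.

Step 9
Reactants: 17 methyl 2-[bis(2,2,2-trifluoroethoxy)phosphoryl]acetate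
Product: 19 methyl 2-[bis(2,2,2-trifluoroethoxy)phosphoryl]-2-bromoacetate, via dibromophosphonate 18 (not isolated)
Conditions: aq. NaOBr (2.2 equiv, freshly prepared solution), 0 °C; then SnCl2·2H2O (1.0 equiv), EtOH/H2O, 0 °C
Reagents that add atoms: sodium hypobromite, [Na+].[O-]Br
Why: Hypobromite dibrominates the doubly activated methylene through its enolate, and SnCl2 then removes one bromine by reduction of the electron-poor geminal dibromide and stops at the monobromide (the established halogenation/partial reduction sequence for phosphonoacetates).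

Step 10
Reactants: 16 (2S,4E,6E)-9-[4-(furan-3-ylmethyl)furan-3-yl]-2,6-dimethylnona-4,6-dienal; 19 methyl 2-[bis(2,2,2-trifluoroethoxy)phosphoryl]-2-bromoacetate
Product: 20 methyl (2E,4S,6E,8E)-2-bromo-11-[4-(furan-3-ylmethyl)furan-3-yl]-4,8-dimethylundeca-2,6,8-trienoate
Conditions: 19, t-BuOK, 18-crown-6, THF, −78 °C; then 16, −78 °C
Reagents that add atoms: none
Why: Horner–Wadsworth–Emmons olefination with the bis(trifluoroethyl) bromophosphonate eliminates fast and irreversibly from the kinetic adduct (Still–Gennari-type control) and should place the side chain cis to the ester, that is the (E)-α-bromoacrylate with Br trans to C7; the low temperature protects the α-stereocentre of 16.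

Step 11
Reactants: 20 methyl (2E,4S,6E,8E)-2-bromo-11-[4-(furan-3-ylmethyl)furan-3-yl]-4,8-dimethylundeca-2,6,8-trienoate
Product: 21 (2E,4S,6E,8E)-2-bromo-11-[4-(furan-3-ylmethyl)furan-3-yl]-4,8-dimethylundeca-2,6,8-trienoic acid
Conditions: LiOH·H2O (3 equiv), THF/H2O, 0 °C → rt; then 1 M HCl to pH 3 at 0 °C
Reagents that add atoms: lithium hydroxide, [Li+].[OH-]
Why: Saponification of the methyl ester; the vinylic bromide is cis to the β-hydrogen and so cannot undergo anti-dehydrobromination, and the alkene geometry should be kept.

Step 12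
Reactants: 21 (2E,4S,6E,8E)-2-bromo-11-[4-(furan-3-ylmethyl)furan-3-yl]-4,8-dimethylundeca-2,6,8-trienoic acid
Product: 22 (2E,4S,6E,8E)-2-bromo-11-[4-(furan-3-ylmethyl)furan-3-yl]-4,8-dimethylundeca-2,6,8-trienoyl chloride
Conditions: 1-chloro-N,N,2-trimethylprop-1-en-1-amine (1.2 equiv), CH2Cl2, 0 °C → rt; volatiles removed, used crude
Reagents that add atoms: 1-chloro-N,N,2-trimethylprop-1-en-1-amine, CC(C)=C(Cl)N(C)C
Why: The α-chloroenamine converts the acid into the acid chloride under neutral conditions with a neutral amide as the only by-product, so no HCl reaches the furans, the diene or the bromoalkene.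

Step 13
Reactants: 23 trimethylsilyl propanoate
Product: 24 1,1-bis(trimethylsilyloxy)prop-1-ene
Conditions: TMSOTf (1.1 equiv), Et3N (1.2 equiv), Et2O, 0 °C → rt; distillation
Reagents that add atoms: trimethylsilyl trifluoromethanesulfonate, C[Si](C)(C)OS(=O)(=O)C(F)(F)F
Why: Soft enolisation and O-silylation of a silyl ester: the silyl triflate activates the carbonyl, the amine removes the α-proton, and the ketene bis-silyl acetal forms without strong base.

Step 14
Reactants: 22 (2E,4S,6E,8E)-2-bromo-11-[4-(furan-3-ylmethyl)furan-3-yl]-4,8-dimethylundeca-2,6,8-trienoyl chloride; 24 1,1-bis(trimethylsilyloxy)prop-1-ene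
Product: 27 (5E)-5-[(2S,4E,6E)-9-[4-(furan-3-ylmethyl)furan-3-yl]-2,6-dimethylnona-4,6-dien-1-ylidene]-4-hydroxy-3-methylfuran-2(5H)-one, via silyl β-keto ester 25 (not isolated), via cesium β-keto carboxylate 26 (not isolated)
Conditions: 24 (1.3 equiv), THF, 0 → 40 °C; then MeOH (2.5 equiv), Cs2CO3 (4 equiv), CuI (15 mol %), trans-N,N′-dimethylcyclohexane-1,2-diamine (30 mol %), 60 °C; work-up at pH 3–4
Reagents that add atoms: none
Why: Proposed new method: the nucleophilic carbon of the ketene bis-silyl acetal attacks the acyl chloride carbon of 22 (uncatalysed Claisen-type C-acylation, known for silyl ketene acetals and acid chlorides) and forms C3–C4, and methanolysis with Cs2CO3 then unmasks the β-keto carboxylate 26, whose carboxylate oxygen sits five atoms from the vinylic C5–Br bond. The carboxylate bound to monovalent copper undergoes oxidative addition into C5–Br and C–O reductive elimination from trivalent copper to form O1–C5; the closest known reaction type is the CuI/diamine-catalysed intramolecular O-vinylation of bromoalkenoic acids to enol lactones, and what is new is its use on an α-bromo enone held in a β-keto acid and its telescoping with the acylation. The tetronic acid ring closes in the 5-exo mode at the vinylic carbon through a six-membered cupracycle, leaving C5=C6 exocyclic. No stereocentre is created: C3 becomes sp2 on enolisation, C7 is remote from both reacting sites, and the E geometry of C5=C6 is transferred with retention from 22, in which Br is trans to the side chain. The step needs C- over O-acylation and 1,2- over 1,4-attack, which the carbon terminus of the silyl ketene acetal and the hard acyl chloride should secure. It also needs 5-exo C–O coupling over decarboxylation or 6-endo oxa-Michael addition, which should be secured by holding 26 as its enolised dianion (neither an enone nor a free β-keto acid) with the carboxylate next to the C–Br bond.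

**Compound list**

1 | 3,4-dibromofuran | Brc1cocc1Br | starting material
2 | furan-3-carbaldehyde | O=Cc1ccoc1 | starting material
3 | 3-bromo-4-lithiofuran | [Li]c1cocc1Br | intermediate
4 | (4-bromofuran-3-yl)(furan-3-yl)methanol (racemic) | OC(c1ccoc1)c1cocc1Br | intermediate
5 | 3-bromo-4-(furan-3-ylmethyl)furan | Brc1cocc1Cc1ccoc1 | intermediate
6 | oxetane | C1COC1 | starting material
7 | [4-(furan-3-ylmethyl)furan-3-yl]lithium | [Li]c1cocc1Cc1ccoc1 | intermediate
8 | 3-[4-(furan-3-ylmethyl)furan-3-yl]propan-1-ol | OCCCc1cocc1Cc1ccoc1 | intermediate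
9 | 3-[4-(furan-3-ylmethyl)furan-3-yl]propanal | O=CCCc1cocc1Cc1ccoc1 | intermediate
10 | 2-(triphenyl-λ5-phosphanylidene)propanal | CC(C=O)=P(c1ccccc1)(c1ccccc1)c1ccccc1 | starting material
11 | (2E)-5-[4-(furan-3-ylmethyl)furan-3-yl]-2-methylpent-2-enal | O=C/C(C)=C/CCc1cocc1Cc1ccoc1 | intermediate
12 | 3-(furan-3-ylmethyl)-4-[(3E,5E)-6-iodo-4-methylhexa-3,5-dien-1-yl]furan | I/C=C/C(C)=C/CCc1cocc1Cc1ccoc1 | intermediate
13 | methyl (2R)-3-bromo-2-methylpropanoate | COC(=O)[C@@H](C)CBr | starting material
14 | bromo[(2R)-3-methoxy-2-methyl-3-oxopropyl]zinc | COC(=O)[C@@H](C)C[Zn]Br | intermediate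
15 | methyl (2S,4E,6E)-9-[4-(furan-3-ylmethyl)furan-3-yl]-2,6-dimethylnona-4,6-dienoate | COC(=O)[C@@H](C)C/C=C/C(C)=C/CCc1cocc1Cc1ccoc1 | intermediate
16 | (2S,4E,6E)-9-[4-(furan-3-ylmethyl)furan-3-yl]-2,6-dimethylnona-4,6-dienal | O=C[C@@H](C)C/C=C/C(C)=C/CCc1cocc1Cc1ccoc1 | intermediate
17 | methyl 2-[bis(2,2,2-trifluoroethoxy)phosphoryl]acetate | COC(=O)CP(=O)(OCC(F)(F)F)OCC(F)(F)F | starting material
18 | methyl 2-[bis(2,2,2-trifluoroethoxy)phosphoryl]-2,2-dibromoacetate | COC(=O)C(Br)(Br)P(=O)(OCC(F)(F)F)OCC(F)(F)F | intermediate
19 | methyl 2-[bis(2,2,2-trifluoroethoxy)phosphoryl]-2-bromoacetate (racemic) | COC(=O)C(Br)P(=O)(OCC(F)(F)F)OCC(F)(F)F | intermediate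
20 | methyl (2E,4S,6E,8E)-2-bromo-11-[4-(furan-3-ylmethyl)furan-3-yl]-4,8-dimethylundeca-2,6,8-trienoate | COC(=O)/C(Br)=C\[C@@H](C)C/C=C/C(C)=C/CCc1cocc1Cc1ccoc1 | intermediate
21 | (2E,4S,6E,8E)-2-bromo-11-[4-(furan-3-ylmethyl)furan-3-yl]-4,8-dimethylundeca-2,6,8-trienoic acid | OC(=O)/C(Br)=C\[C@@H](C)C/C=C/C(C)=C/CCc1cocc1Cc1ccoc1 | intermediate
22 | (2E,4S,6E,8E)-2-bromo-11-[4-(furan-3-ylmethyl)furan-3-yl]-4,8-dimethylundeca-2,6,8-trienoyl chloride | ClC(=O)/C(Br)=C\[C@@H](C)C/C=C/C(C)=C/CCc1cocc1Cc1ccoc1 | intermediate
23 | trimethylsilyl propanoate | CCC(=O)O[Si](C)(C)C | starting material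
24 | 1,1-bis(trimethylsilyloxy)prop-1-ene | CC=C(O[Si](C)(C)C)O[Si](C)(C)C | intermediate
25 | trimethylsilyl (4E,6S,8E,10E)-4-bromo-13-[4-(furan-3-ylmethyl)furan-3-yl]-2,6,10-trimethyl-3-oxotrideca-4,8,10-trienoate (C2 epimers) | C[Si](C)(C)OC(=O)C(C)C(=O)/C(Br)=C\[C@@H](C)C/C=C/C(C)=C/CCc1cocc1Cc1ccoc1 | intermediate
26 | cesium (4E,6S,8E,10E)-4-bromo-13-[4-(furan-3-ylmethyl)furan-3-yl]-2,6,10-trimethyl-3-oxotrideca-4,8,10-trienoate (C2 epimers) | [Cs+].[O-]C(=O)C(C)C(=O)/C(Br)=C\[C@@H](C)C/C=C/C(C)=C/CCc1cocc1Cc1ccoc1 | intermediate
27 | (5E)-5-[(2S,4E,6E)-9-[4-(furan-3-ylmethyl)furan-3-yl]-2,6-dimethylnona-4,6-dien-1-ylidene]-4-hydroxy-3-methylfuran-2(5H)-one | CC1=C(O)/C(=C\[C@@H](C)C/C=C/C(C)=C/CCc2cocc2Cc2ccoc2)OC1=O | target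

**Summary**

Total step count: 14. Longest linear sequence: 12 (steps 1–8, 10, 11, 12, 14); steps 9 and 13 are one-step reagent branches.

Steps most likely to fail:

Step 14. The two stages may interfere (incomplete C-acylation, or Michael addition once the enolate is freed). The β-keto carboxylate may also lose CO2, or close in the 6-endo sense by oxa-Michael addition and loss of HBr to a pyranone, before copper forms the C–O bond. The fallback sets out from 22 and comes back to the route at 25. The two bonds are made in separate operations of known type. LiN(i-Pr)2 in THF at −78 °C converts tert-butyl propanoate into lithium 1-(tert-butoxy)prop-1-en-1-olate F1, which is C-acylated by 22 at −78 °C (ester-enolate Claisen acylation) to give the chromatographable tert-butyl β-keto ester F2. TMSOTf/2,6-lutidine in CH2Cl2 at 0 °C then exchanges the tert-butyl for the trimethylsilyl ester and gives 25. This is treated alone with MeOH, Cs2CO3, CuI and the diamine (the known copper-catalysed lactonisation of a bromoalkenoic acid) to reach 27.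

Step 2. The furylic cation may alkylate a second furan ring, or the furans may open under acid, faster than hydride capture. The fallback sets out from 1 and comes back at 5; it avoids the cation by making the diarylmethane C–C bond by cross-coupling. 3-(Chloromethyl)furan F3 is made from commercial furan-3-ylmethanol (MeSO2Cl, Et3N, LiCl, CH2Cl2). Compound 3, generated from 1 and n-BuLi as in step 1, is transmetallated with ZnCl2 to (4-bromofuran-3-yl)zinc chloride F4. F4 is coupled with F3 under Pd(PPh3)4 catalysis in THF at 40 °C (Negishi coupling; the furylmethyl chloride should add to zerovalent palladium faster than the furyl bromide) to give 5 directly.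

Step 8. Over-reduction to the primary alcohol, or α-epimerisation if the aluminium hemiacetal collapses before the quench, may erode yield or optical purity. The fallback sets out from 15 and comes back at 16; it uses a two-step redox sequence. Full reduction with i-Bu2AlH (2.5 equiv, CH2Cl2, 0 °C) gives the alcohol (2S,4E,6E)-9-[4-(furan-3-ylmethyl)furan-3-yl]-2,6-dimethylnona-4,6-dien-1-ol F5. Dess–Martin oxidation buffered with pyridine (CH2Cl2, 0 °C) then returns 16.

Further compounds
F1 | step 14 | lithium 1-(tert-butoxy)prop-1-en-1-olate | [Li+].CC=C([O-])OC(C)(C)C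
F2 | step 14 | tert-butyl (4E,6S,8E,10E)-4-bromo-13-[4-(furan-3-ylmethyl)furan-3-yl]-2,6,10-trimethyl-3-oxotrideca-4,8,10-trienoate (C2 epimers) | CC(C)(C)OC(=O)C(C)C(=O)/C(Br)=C\[C@@H](C)C/C=C/C(C)=C/CCc1cocc1Cc1ccoc1
F3 | step 2 | 3-(chloromethyl)furan | ClCc1ccoc1
F4 | step 2 | (4-bromofuran-3-yl)zinc chloride | Cl[Zn]c1cocc1Br
F5 | step 8 | (2S,4E,6E)-9-[4-(furan-3-ylmethyl)furan-3-yl]-2,6-dimethylnona-4,6-dien-1-ol | OC[C@@H](C)C/C=C/C(C)=C/CCc1cocc1Cc1ccoc1
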